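The earlier runs and the new flask are simulated on assumed constants, noise included.

The meeting opened on the vessel: a stirred flask of constant volume, in which Z and X turn the acidic D into G. The question was whether slow feeding pays.

| flask | D | Z | X | remark | time |
|---|---|---|---|---|---|
| amber | 0.50 M | 0.60 equiv | 1.1 equiv | run made earlier |  |
| green | 0.70 M | 0.60 equiv | 1.1 equiv | run made earlier |  |
| teal | 1.1 M | 0.60 equiv | 1.1 equiv | run made earlier |  |
| red | 0.50 M | 0.60 equiv | 0.55 equiv | run made earlier |  |
| oak | 0.50 M | 0.600 equiv (fed, over 20 h) | 1.10 equiv | all else is in the flask from the start; the feed brings no volume worth counting | 25 h |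
| elm | 0.50 M (fed, over 20 h) | 0.600 equiv | 1.10 equiv | all else is in the flask from the start; the feed brings no volume worth counting | 25 h |
| birch | 0.50 M | 0.600 equiv | 1.10 equiv | everything together at the start | 25 h |

- amber (time / h: G / %, D / %): 1.00: 22.2, 56.1; 3.00: 36.6, 51.0; 5.00: 41.1, 48.4; 8.00: 43.9, 47.4; 12.0: 45.0, 46.8; 15.0: 45.5, 47.8
- green (time / h: G / %, D / %): 4.00: 45.7, 47.5; 8.00: 49.9, 46.1; 12.0: 50.2, 45.3; 15.0: 49.8, 44.9; 20.0: 49.8, 45.3; 25.0: 50.2, 45.1
- teal (time / h: G / %, D / %): 2.00: 45.1, 48.9; 3.00: 49.3, 46.2; 6.00: 53.4, 43.8; 10.0: 55.2, 42.9; 15.0: 55.8, 42.4; 25.0: 55.0, 41.8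
- red (time / h: G / %, D / %): 2.00: 19.2, 57.0; 6.00: 25.1, 54.3; 12.0: 28.4, 53.7; 20.0: 29.2, 54.0; 25.0: 28.0, 53.9

(readings scatter by 0.5 percentage points)

- the best flask by amount of G, in percent of the D charged; "all alike" if 1.5 percentage points covers them all (oak / elm / birch / all alike)
- amount of G at the end, in percent of the D charged, oak
- amount of G at the end, in percent of the D charged, elm
- amount of G at the end, in percent of the D charged, birch



The first chemist gave her own reckoning. She treated the fast step as a pre-equilibrium: D and Z form a hidden form of D, and X draws on it. In red, she noted, G stopped near 28.0% with 18.1% of D still hidden. So she read the stop as the end of X, charged at 0.55 equiv, not of base.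

She then timed X from amber. The distance of G from its last reading fell from 8.9 percentage points to 4.4 points between 3.00 h and 5.00 h. That reading gives X a mean life of 2.84 h. She warned that this clock also counts X going to G, so it runs short.

Amber made 22.2% of G in its first 1.00 h, more than the 5.00% of D that elm's feed brings in that time. So she expected each fed portion to become G promptly while cX lasts. She defined the feed window, the mean life of X over the feed time, as 14.2%. Multiplying the fed charge by it, she committed to about 8.52% for oak and 14.2% for elm, both on the low side. Birch, she said, repeats amber, near 45.5%.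

The forecaster disagreed, with 44.5% for oak, 45.5% for elm, 45.5% for birch, and the verdict all alike. His ground was: “Slow feeding should therefore change little.”

The flasks gave 16.9% for oak, 21.6% for elm and 45.8% for birch, so birch leads.

    X + J → G (k = 1.75 M⁻¹ h⁻¹)
    X → Q (k = 0.220 h⁻¹)
    D + Z ⇌ E + J, settled at all times (K = 1.16)

In birch, the step from X to Q alone halves X in 3.2 h, shorter than the 20 h feed of oak and elm. When that feed ended, oak held 0.132% of its X and elm 0.110% of its X, with G at 16.8% and 21.6%, more than her 8.52% and 14.2%. With D fed over 6.00 h, the window of elm widens from 14.2% to 47.3%, and that flask gives 35.1% of G.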